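**Retrosynthetic overview**
1. The target is the isofraxidin ether of a 9βH-drim-7-en-3-one. The C11–O aryl ether is cut first (Mitsunobu union with isofraxidin), and the C3 ketone is carried as a protected (3S)-carbinol until the last step.
2. The route rests on ring B: its carbons C5–C10, with the methyl groups on C8 and C10, are read as the ring of a 2,4-dimethylphenol carrying its hydroxyl on C7, so the quaternary C10 is the position para to oxygen. The C7 oxygen is later removed through the C7–C8 enol triflate, leaving the C7=C8 alkene.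
3. Key disconnection C1–C10: the phenolate of a C1 mesylate alkylates its own para carbon, closing ring A onto the arene as a cross-conjugated 5,8-dien-7-one. C9–C11 then comes from cuprate addition and H5 from Li/NH3 reduction.
4. The precursor comes from 5-bromo-2,4-dimethylphenol and methyl isobutyrate (C4–C5 bond by palladium-catalysed α-arylation). C3 is set by Brown allylation, and C1–C2 by ozonolytic shortening of the allyl group.
5. Ring order: ring B is present from the start as the arene, ring A is formed in step 10, and the two coumarin rings arrive intact with isofraxidin in step 17.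

Key step: step 10

Assumption: drimane numbering and the steroid α/β convention (C10 methyl β) are used; the target has H5 α and C11 α on C9 (9βH), that is (5R,9R,10S); C8 in 19 to 21 is drawn as the more stable 8α-methyl epimer, and the other epimer would serve equally because C8 becomes sp2 in step 13.

**Route**

Step 1
Reactants: 1 5-bromo-2,4-dimethylphenol
Product: 2 1-(benzyloxy)-5-bromo-2,4-dimethylbenzene
Conditions: BnBr, K2CO3, DMF, rt
Reagents that add atoms: benzyl bromide, BrCc1ccccc1
Why: Williamson etherification masks the phenol as a benzyl ether that withstands the strong bases and hydrides ahead and can later be removed by hydrogenolysis without touching a silyl ether or a mesylate.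

Step 2
Reactants: 2 1-(benzyloxy)-5-bromo-2,4-dimethylbenzene; 3 methyl isobutyrate
Product: 5 methyl 2-[5-(benzyloxy)-2,4-dimethylphenyl]-2-methylpropanoate, via lithium enolate of methyl isobutyrate 4 (not isolated)
Conditions: Cy2NH, n-BuLi, toluene, 0 °C; 3, rt; then 2, Pd2(dba)3 (1 mol %), P(t-Bu)3 (2 mol %), rt
Reagents that add atoms: none
Why: Palladium-catalysed α-arylation of an ester enolate (Buchwald–Hartwig type, zerovalent palladium with the bulky electron-rich P(t-Bu)3) couples the fully substituted lithium enolate with the ortho-substituted aryl bromide at room temperature and forges the C4–C5 bond with the quaternary C4 in place.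

Step 3
Reactants: 5 methyl 2-[5-(benzyloxy)-2,4-dimethylphenyl]-2-methylpropanoate
Product: 6 2-[5-(benzyloxy)-2,4-dimethylphenyl]-2-methylpropan-1-ol
Conditions: LiAlH4, THF, 0 °C → rt
Reagents that add atoms: none
Why: Hydride reduction of the ester, the only reducible group present, gives the neopentyl alcohol cleanly, where a partial reduction to the aldehyde would be hard to stop.

Step 4
Reactants: 6 2-[5-(benzyloxy)-2,4-dimethylphenyl]-2-methylpropan-1-ol
Product: 7 2-[5-(benzyloxy)-2,4-dimethylphenyl]-2-methylpropanal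
Conditions: Dess–Martin periodinane, CH2Cl2, rt
Reagents that add atoms: none
Why: Dess–Martin oxidation of the primary alcohol gives an aldehyde that has no α-hydrogen and therefore cannot enolise or be oxidised further under these conditions.

Step 5
Reactants: 7 2-[5-(benzyloxy)-2,4-dimethylphenyl]-2-methylpropanal
Product: 9 (3S)-2-[5-(benzyloxy)-2,4-dimethylphenyl]-2-methylhex-5-en-3-ol, via diisopinocampheylborinate ester 8 (not isolated)
Conditions: (−)-Ipc2BOMe [(+)-α-pinene series], allylMgBr, Et2O, 0 °C → rt, Mg salts filtered off; 7, Et2O, −100 °C; NaOH, H2O2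
Reagents that add atoms: allylmagnesium bromide, C=CC[Mg]Br
Why: Brown asymmetric allylboration through a closed chair (Zimmerman–Traxler) transition state, in which the isopinocampheyl groups of the (+)-α-pinene-derived reagent send the allyl group to the Si face of the non-enolisable α-quaternary aldehyde (the sense established for pivalaldehyde and benzaldehyde), should set C3 as (S), and alkaline peroxide releases the alcohol from the borinate.

Step 6
Reactants: 9 (3S)-2-[5-(benzyloxy)-2,4-dimethylphenyl]-2-methylhex-5-en-3-ol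
Product: 10 tert-butyl{[(3S)-2-[5-(benzyloxy)-2,4-dimethylphenyl]-2-methylhex-5-en-3-yl]oxy}dimethylsilane
Conditions: TBSOTf, 2,6-lutidine, CH2Cl2, 0 °C → rt
Reagents that add atoms: tert-butyldimethylsilyl trifluoromethanesulfonate, CC(C)(C)[Si](C)(C)OS(=O)(=O)C(F)(F)F
Why: Silylation of the hindered neopentyl-type secondary alcohol with the reactive silyl triflate and a hindered pyridine base installs the bulky C3 ether that is meant to sit equatorial in the ring-closing transition state.

Step 7
Reactants: 10 tert-butyl{[(3S)-2-[5-(benzyloxy)-2,4-dimethylphenyl]-2-methylhex-5-en-3-yl]oxy}dimethylsilane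
Product: 13 (3S)-4-[5-(benzyloxy)-2,4-dimethylphenyl]-3-(tert-butyldimethylsilyloxy)-4-methylpentan-1-ol, via ozonide 11 (not isolated), via aldehyde 12 (not isolated)
Conditions: O3, CH2Cl2, −78 °C (Sudan Red 7B end point); PPh3, −78 °C → rt; MeOH, NaBH4, 0 °C
Reagents that add atoms: ozone, [O-][O+]=O
Why: Ozonolysis of the terminal alkene, which reacts far faster with ozone than the alkoxyarene when the gas is titrated against a dye, followed by PPh3 reduction of the ozonide and NaBH4 reduction of the aldehyde, shortens the allyl group to the C2–C1 unit with its primary alcohol and leaves C3 untouched.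

Step 8
Reactants: 13 (3S)-4-[5-(benzyloxy)-2,4-dimethylphenyl]-3-(tert-butyldimethylsilyloxy)-4-methylpentan-1-ol
Product: 14 (3S)-4-[5-(benzyloxy)-2,4-dimethylphenyl]-3-(tert-butyldimethylsilyloxy)-4-methylpentyl methanesulfonate
Conditions: MsCl, Et3N, CH2Cl2, 0 °C
Reagents that add atoms: methanesulfonyl chloride, CS(Cl)(=O)=O
Why: Mesylation (sulfonyl transfer to the unhindered primary alcohol) provides the leaving group on C1.

Step 9
Reactants: 14 (3S)-4-[5-(benzyloxy)-2,4-dimethylphenyl]-3-(tert-butyldimethylsilyloxy)-4-methylpentyl methanesulfonate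
Product: 15 5-[(3S)-3-(tert-butyldimethylsilyloxy)-5-(methylsulfonyloxy)-2-methylpentan-2-yl]-2,4-dimethylphenol
Conditions: H2 (1 atm), Pd/C, EtOAc, rt
Reagents that add atoms: none
Why: Hydrogenolysis of the aryl benzyl ether over Pd/C under neutral conditions frees the phenol, while the primary mesylate and the silyl ether are not reduced.

Step 10
Reactants: 15 5-[(3S)-3-(tert-butyldimethylsilyloxy)-5-(methylsulfonyloxy)-2-methylpentan-2-yl]-2,4-dimethylphenol
Product: 17 (3S,10R)-3-(tert-butyldimethylsilyloxy)-11-nor-drima-5,8-dien-7-one, via potassium phenolate 16 (not isolated)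
Conditions: KOtBu (1.05 equiv), t-BuOH, 0.01 M, 60 °C
Reagents that add atoms: none
Why: With one equivalent of KOtBu the phenol becomes phenolate 16, an ambident nucleophile that attacks the CH2–OMs carbon C1 with C10, the ring carbon para to oxygen, by backside (SN2) displacement; aromatic stabilisation is given up in exchange for the C7=O bond of a cross-conjugated cyclohexadienone, the outcome known for base-promoted intramolecular C-alkylation of para-substituted phenols (phenolate participation of the Winstein–Masamune type). Ring A (C10, C1, C2, C3, C4, C5) closes in the 6-exo-tet mode. The new quaternary centre C10 is controlled by the (3S) centre through a chair-like transition state with the C3 silyloxy group equatorial, so the chain adds to the arene face that leaves the C10 methyl cis to the C3 oxygen (3β,10β); the C10 epimer is a diastereomer and is removed by chromatography, so it cannot lower the enantiomeric purity once C3 is oxidised. The step needs attack at C10 and not at the free ortho carbon C6 or at oxygen: O-alkylation within the molecule is ruled out by the meta relation of oxygen and chain, O-alkylation between molecules is held back by high dilution and by the hydrogen-bonded oxygen in t-BuOH, and closure on C6 would turn one C4 methyl into the arene plane against the C10 methyl, whereas closure on C10 places that methyl next to H6. Because all the base is consumed by the phenol, no free tert-butoxide remains to eliminate the mesylate, and the product has no enolisable hydrogen and should be stable to the conditions.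

Step 11
Reactants: 17 (3S,10R)-3-(tert-butyldimethylsilyloxy)-11-nor-drima-5,8-dien-7-one
Product: 19 3β-(tert-butyldimethylsilyloxy)-11-(methoxymethoxy)-8βH,9βH-drim-5-en-7-one, via trimethylsilyl dienol ether 18 (not isolated)
Conditions: Bu3SnCH2OMOM, n-BuLi, THF, −78 °C; CuBr·SMe2, −78 °C; TMSCl, 17, −78 → −40 °C; aq NH4Cl/NH3; K2CO3, MeOH, rt
Reagents that add atoms: tributyl[(methoxymethoxy)methyl]stannane, CCCC[Sn](CCCC)(CCCC)COCOC
Why: Conjugate addition of an α-alkoxymethyl Gilman cuprate, accelerated by TMSCl, should take place at C9 (the hydrogen-bearing β-carbon of the C8=C9 enone) and not at the fully substituted C5, and from the α face away from the C10 methyl that stands over the β face, as methyl cuprates do at C1 of steroidal 1,4-dien-3-ones, which sets C9 with C11 α; methanolysis of the silyl dienol ether then gives the C5=C6 enone with the C8 methyl in the more stable equatorial α position.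

Step 12
Reactants: 19 3β-(tert-butyldimethylsilyloxy)-11-(methoxymethoxy)-8βH,9βH-drim-5-en-7-one
Product: 21 3β-(tert-butyldimethylsilyloxy)-11-(methoxymethoxy)-5αH,8βH,9βH-driman-7-one, via lithium 6-en-7-olate 20 (not isolated)
Conditions: Li, NH3 (l), THF, t-BuOH (1 equiv), −78 °C; isoprene; NH4Cl
Reagents that add atoms: none
Why: Dissolving-metal reduction of the remaining enone protonates the β-carbon C5 axially from the α face, the stereoelectronically allowed and more stable trans-fused outcome known from Li/NH3 reduction of steroidal 5-en-7-ones, which sets H5 trans to the C10 methyl, while the lithium enolate shields C7 from further reduction until the NH4Cl quench.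

Step 13
Reactants: 21 3β-(tert-butyldimethylsilyloxy)-11-(methoxymethoxy)-5αH,8βH,9βH-driman-7-one
Product: 23 3β-(tert-butyldimethylsilyloxy)-11-(methoxymethoxy)-7-(trimethylsilyloxy)-5αH,9βH-drim-7-ene, via bromomagnesium 7-en-7-olate 22 (not isolated)
Conditions: i-Pr2NH, EtMgBr, Et2O, rt; 21, rt, 12 h; TMSCl, Et3N, HMPA, rt
Reagents that add atoms: chlorotrimethylsilane, C[Si](C)(C)Cl
Why: Thermodynamic enolisation with i-Pr2NMgBr (Krafft–Holton conditions) lets the magnesium enolates equilibrate to the tetrasubstituted C7–C8 enolate, whose C8 methyl suffers little allylic strain because the C9 side chain is pseudoaxial, and silylation fixes this regiochemistry as the silyl enol ether.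

Step 14
Reactants: 23 3β-(tert-butyldimethylsilyloxy)-11-(methoxymethoxy)-7-(trimethylsilyloxy)-5αH,9βH-drim-7-ene
Product: 25 3β-(tert-butyldimethylsilyloxy)-11-(methoxymethoxy)-5αH,9βH-drim-7-en-7-yl trifluoromethanesulfonate, via lithium 7-en-7-olate 24 (not isolated)
Conditions: MeLi, THF, 0 °C; PhNTf2, −78 °C → rt; aq NH4Cl
Reagents that add atoms: N-phenylbis(trifluoromethanesulfonimide), O=S(=O)(N(c1ccccc1)S(=O)(=O)C(F)(F)F)C(F)(F)F
Why: Cleavage of the trimethylsilyl enol ether with MeLi regenerates the lithium enolate without loss of regiochemistry, since no proton source is present, and O-triflation of this enolate with PhNTf2 gives the enol triflate.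

Step 15
Reactants: 25 3β-(tert-butyldimethylsilyloxy)-11-(methoxymethoxy)-5αH,9βH-drim-7-en-7-yl trifluoromethanesulfonate
Product: 26 3β-(tert-butyldimethylsilyloxy)-11-(methoxymethoxy)-5αH,9βH-drim-7-ene
Conditions: Pd(OAc)2 (5 mol %), PPh3 (10 mol %), HCO2H, Bu3N, DMF, 60 °C
Reagents that add atoms: none
Why: Palladium-catalysed formate reduction of the enol triflate (Cacchi conditions: oxidative addition to zerovalent palladium, formate exchange, loss of CO2 and reductive elimination) replaces the triflate by hydrogen and leaves the C7=C8 alkene where the enolate double bond had been.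

Step 16
Reactants: 26 3β-(tert-butyldimethylsilyloxy)-11-(methoxymethoxy)-5αH,9βH-drim-7-ene
Product: 27 5αH,9βH-drim-7-ene-3β,11-diol
Conditions: HCl (1.25 M in MeOH), 0 → 40 °C
Reagents that add atoms: none
Why: Acid-catalysed methanolysis removes the MOM acetal (transacetalisation to dimethoxymethane) and the silyl ether (silyl transfer to methanol) in one operation under conditions mild enough that the trisubstituted alkene should not migrate.

Step 17
Reactants: 27 5αH,9βH-drim-7-ene-3β,11-diol; 28 isofraxidin
Product: 29 7-{[(3S,5R,9R,10S)-3-hydroxy-9βH-drim-7-en-11-yl]oxy}-6,8-dimethoxy-2H-chromen-2-one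
Conditions: PPh3, DIAD, THF, 0 → 40 °C
Reagents that add atoms: none
Why: Mitsunobu etherification should engage only the primary C11 alcohol, since substitution at the neopentyl secondary C3 carbinol is not feasible, and the acidic 7-hydroxyl of isofraxidin (pKa about 8) displaces the oxyphosphonium group at the CH2 carbon, where no stereocentre is involved.

Step 18
Reactants: 29 7-{[(3S,5R,9R,10S)-3-hydroxy-9βH-drim-7-en-11-yl]oxy}-6,8-dimethoxy-2H-chromen-2-one
Product: 30 7-{[(1R,4aR,8aS)-2,5,5,8a-tetramethyl-6-oxo-1,4,4a,5,6,7,8,8a-octahydronaphthalen-1-yl]methoxy}-6,8-dimethoxy-2H-chromen-2-one (CNP0127079.1)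
Conditions: Dess–Martin periodinane, CH2Cl2, rt
Reagents that add atoms: none
Why: Dess–Martin oxidation converts the secondary C3 alcohol into the ketone under neutral conditions that leave the coumarin, the aryl ether and the alkene alone, and removes the controller stereocentre after it has set C10.

**Compound list**
1 | 5-bromo-2,4-dimethylphenol | Cc1cc(C)c(Br)cc1O | starting material
2 | 1-(benzyloxy)-5-bromo-2,4-dimethylbenzene | Cc1cc(C)c(Br)cc1OCc1ccccc1 | intermediate
3 | methyl isobutyrate | COC(=O)C(C)C | starting material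
4 | lithium enolate of methyl isobutyrate | COC(O[Li])=C(C)C | intermediate
5 | methyl 2-[5-(benzyloxy)-2,4-dimethylphenyl]-2-methylpropanoate | COC(=O)C(C)(C)c1cc(OCc2ccccc2)c(C)cc1C | intermediate
6 | 2-[5-(benzyloxy)-2,4-dimethylphenyl]-2-methylpropan-1-ol | OCC(C)(C)c1cc(OCc2ccccc2)c(C)cc1C | intermediate
7 | 2-[5-(benzyloxy)-2,4-dimethylphenyl]-2-methylpropanal | O=CC(C)(C)c1cc(OCc2ccccc2)c(C)cc1C | intermediate
8 | diisopinocampheylborinate ester of 9 (isopinocampheyl groups of the (+)-α-pinene series) | C=CC[C@H](OB([C@@H]1C[C@@H]2C[C@@H](C2(C)C)[C@H]1C)[C@@H]1C[C@@H]2C[C@@H](C2(C)C)[C@H]1C)C(C)(C)c1cc(OCc2ccccc2)c(C)cc1C | intermediate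
9 | (3S)-2-[5-(benzyloxy)-2,4-dimethylphenyl]-2-methylhex-5-en-3-ol | C=CC[C@H](O)C(C)(C)c1cc(OCc2ccccc2)c(C)cc1C | intermediate
10 | tert-butyl{[(3S)-2-[5-(benzyloxy)-2,4-dimethylphenyl]-2-methylhex-5-en-3-yl]oxy}dimethylsilane | C=CC[C@H](O[Si](C)(C)C(C)(C)C)C(C)(C)c1cc(OCc2ccccc2)c(C)cc1C | intermediate
11 | ozonide of 10 (3-substituted 1,2,4-trioxolane, both epimers at the ring carbon) | C1OOC(C[C@H](O[Si](C)(C)C(C)(C)C)C(C)(C)c2cc(OCc3ccccc3)c(C)cc2C)O1 | intermediate
12 | (3S)-4-[5-(benzyloxy)-2,4-dimethylphenyl]-3-(tert-butyldimethylsilyloxy)-4-methylpentanal | O=CC[C@H](O[Si](C)(C)C(C)(C)C)C(C)(C)c1cc(OCc2ccccc2)c(C)cc1C | intermediate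
13 | (3S)-4-[5-(benzyloxy)-2,4-dimethylphenyl]-3-(tert-butyldimethylsilyloxy)-4-methylpentan-1-ol | OCC[C@H](O[Si](C)(C)C(C)(C)C)C(C)(C)c1cc(OCc2ccccc2)c(C)cc1C | intermediate
14 | (3S)-4-[5-(benzyloxy)-2,4-dimethylphenyl]-3-(tert-butyldimethylsilyloxy)-4-methylpentyl methanesulfonate | CS(=O)(=O)OCC[C@H](O[Si](C)(C)C(C)(C)C)C(C)(C)c1cc(OCc2ccccc2)c(C)cc1C | intermediate
15 | 5-[(3S)-3-(tert-butyldimethylsilyloxy)-5-(methylsulfonyloxy)-2-methylpentan-2-yl]-2,4-dimethylphenol | CS(=O)(=O)OCC[C@H](O[Si](C)(C)C(C)(C)C)C(C)(C)c1cc(O)c(C)cc1C | intermediate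
16 | potassium phenolate of 15 | CS(=O)(=O)OCC[C@H](O[Si](C)(C)C(C)(C)C)C(C)(C)c1cc([O-])c(C)cc1C.[K+] | intermediate
17 | (3S,10R)-3-(tert-butyldimethylsilyloxy)-11-nor-drima-5,8-dien-7-one, equal to (4aR,7S)-7-(tert-butyldimethylsilyloxy)-3,4a,8,8-tetramethyl-5,6,7,8-tetrahydronaphthalen-2(4aH)-one (3β-silyloxy, 10β-methyl) | C1=C(C)C(=O)C=C2C(C)(C)[C@@H](O[Si](C)(C)C(C)(C)C)CC[C@]12C | intermediate
18 | 3β-(tert-butyldimethylsilyloxy)-11-(methoxymethoxy)-7-(trimethylsilyloxy)-9βH-drima-5,7-diene | COCOC[C@@H]1C(C)=C(O[Si](C)(C)C)C=C2C(C)(C)[C@@H](O[Si](C)(C)C(C)(C)C)CC[C@]12C | intermediate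
19 | 3β-(tert-butyldimethylsilyloxy)-11-(methoxymethoxy)-8βH,9βH-drim-5-en-7-one (8α-methyl, C11 α) | COCOC[C@@H]1[C@H](C)C(=O)C=C2C(C)(C)[C@@H](O[Si](C)(C)C(C)(C)C)CC[C@]12C | intermediate
20 | lithium 3β-(tert-butyldimethylsilyloxy)-11-(methoxymethoxy)-5αH,8βH,9βH-drim-6-en-7-olate | COCOC[C@@H]1[C@H](C)C(O[Li])=C[C@H]2C(C)(C)[C@@H](O[Si](C)(C)C(C)(C)C)CC[C@]12C | intermediate
21 | 3β-(tert-butyldimethylsilyloxy)-11-(methoxymethoxy)-5αH,8βH,9βH-driman-7-one | COCOC[C@@H]1[C@H](C)C(=O)C[C@H]2C(C)(C)[C@@H](O[Si](C)(C)C(C)(C)C)CC[C@]12C | intermediate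
22 | bromomagnesium 3β-(tert-butyldimethylsilyloxy)-11-(methoxymethoxy)-5αH,9βH-drim-7-en-7-olate | COCOC[C@@H]1C(C)=C(O[Mg]Br)C[C@H]2C(C)(C)[C@@H](O[Si](C)(C)C(C)(C)C)CC[C@]12C | intermediate
23 | 3β-(tert-butyldimethylsilyloxy)-11-(methoxymethoxy)-7-(trimethylsilyloxy)-5αH,9βH-drim-7-ene | COCOC[C@@H]1C(C)=C(O[Si](C)(C)C)C[C@H]2C(C)(C)[C@@H](O[Si](C)(C)C(C)(C)C)CC[C@]12C | intermediate
24 | lithium 3β-(tert-butyldimethylsilyloxy)-11-(methoxymethoxy)-5αH,9βH-drim-7-en-7-olate | COCOC[C@@H]1C(C)=C(O[Li])C[C@H]2C(C)(C)[C@@H](O[Si](C)(C)C(C)(C)C)CC[C@]12C | intermediate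
25 | 3β-(tert-butyldimethylsilyloxy)-11-(methoxymethoxy)-5αH,9βH-drim-7-en-7-yl trifluoromethanesulfonate | COCOC[C@@H]1C(C)=C(OS(=O)(=O)C(F)(F)F)C[C@H]2C(C)(C)[C@@H](O[Si](C)(C)C(C)(C)C)CC[C@]12C | intermediate
26 | 3β-(tert-butyldimethylsilyloxy)-11-(methoxymethoxy)-5αH,9βH-drim-7-ene | COCOC[C@@H]1C(C)=CC[C@H]2C(C)(C)[C@@H](O[Si](C)(C)C(C)(C)C)CC[C@]12C | intermediate
27 | (3S,5R,9R,10S)-5αH,9βH-drim-7-ene-3β,11-diol | OC[C@@H]1C(C)=CC[C@H]2C(C)(C)[C@@H](O)CC[C@]12C | intermediate
28 | isofraxidin (7-hydroxy-6,8-dimethoxy-2H-chromen-2-one) | COc1cc2ccc(=O)oc2c(OC)c1O | starting material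
29 | 7-{[(3S,5R,9R,10S)-3-hydroxy-9βH-drim-7-en-11-yl]oxy}-6,8-dimethoxy-2H-chromen-2-one | COc1cc2ccc(=O)oc2c(OC)c1OC[C@@H]1C(C)=CC[C@H]2C(C)(C)[C@@H](O)CC[C@]12C | intermediate
30 | 7-{[(1R,4aR,8aS)-2,5,5,8a-tetramethyl-6-oxo-1,4,4a,5,6,7,8,8a-octahydronaphthalen-1-yl]methoxy}-6,8-dimethoxy-2H-chromen-2-one (CNP0127079.1) | COc1cc2ccc(=O)oc2c(OC)c1OC[C@@H]1C(C)=CC[C@H]2C(C)(C)C(=O)CC[C@]12C | target

**Step count**
Total: 18 steps. Longest linear sequence: 18 steps (1 → 30); methyl isobutyrate 3 and isofraxidin 28 enter as purchased compounds in steps 2 and 17.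

**Steps most likely to fail**

Step 10. The process at risk is the regiochemistry of the phenolate alkylation. The phenolate may close on the unsubstituted ortho carbon C6, which also gives a six-membered ring and then rearomatises, or it may alkylate through oxygen between molecules, so that C10 is not quaternised. A weak equatorial preference of the C3 silyloxy group would in addition lower the facial selectivity at C10. The fallback blocks C6 with a removable bromine. Setting out from 15, ortho-bromination (NBS, i-Pr2NH cat, CH2Cl2, 0 °C) at the only free position activated by the hydroxyl should give 2-bromo-3-[(3S)-3-(tert-butyldimethylsilyloxy)-5-(methylsulfonyloxy)-2-methylpentan-2-yl]-4,6-dimethylphenol F1. KOtBu in dilute t-BuOH forms its potassium phenolate F2, which can close only on C10 to give (3S,10R)-6-bromo-3-(tert-butyldimethylsilyloxy)-11-nor-drima-5,8-dien-7-one F3. Reductive removal of the vinylic bromine (Pd(OAc)2, PPh3, HCO2H, Bu3N, DMF, 60 °C) comes back to the route at 17.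

Step 11. The process at risk is the conjugate addition itself. The thermally fragile α-alkoxymethyl cuprate may decompose or add to the carbonyl group before it adds to the α-methylated enone next to the quaternary C10, or the facial selectivity at C9 may be poor. The fallback brings in C11 as a silylmethyl group, a robust hydroxymethyl equivalent. Setting out from 17, (i-PrO)Me2SiCH2MgCl with CuBr·SMe2 (cat) and TMSCl in THF at −78 °C should give the 9α-[(isopropoxydimethylsilyl)methyl] trimethylsilyl dienol ether F4. Work-up with aqueous citric acid hydrolyses it to 3β-(tert-butyldimethylsilyloxy)-11-(isopropoxydimethylsilyl)-8βH,9βH-drim-5-en-7-one F5. Tamao oxidation (H2O2, KF, KHCO3, THF/MeOH, rt) converts the C–Si bond into the alcohol 3β-(tert-butyldimethylsilyloxy)-11-hydroxy-8βH,9βH-drim-5-en-7-one F6. MOMCl and i-Pr2NEt in CH2Cl2 return to the route at 19.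

Step 17. The process at risk is slow substitution at the β-branched C11, which lies next to the quaternary C10, by the doubly ortho-substituted phenol. Elimination toward the allylic C9–H or alkylation of the reduced azodicarboxylate may then take over. The fallback replaces Mitsunobu activation by a sulfonate displacement. Setting out from 26, MgBr2·OEt2 and n-BuSH in Et2O at rt cleave the MOM ether alone to 3β-(tert-butyldimethylsilyloxy)-5αH,9βH-drim-7-en-11-ol F7. Tf2O and pyridine in CH2Cl2 at −78 °C give the primary triflate F8. The caesium salt of 28 (Cs2CO3, DMF, 0 °C → rt) displaces the triflate to the silyl-protected aryl ether F9. HF·pyridine in THF removes the silyl group and comes back to the route at 29.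

**Further compounds**
F1 | step 10 | 2-bromo-3-[(3S)-3-(tert-butyldimethylsilyloxy)-5-(methylsulfonyloxy)-2-methylpentan-2-yl]-4,6-dimethylphenol | CS(=O)(=O)OCC[C@H](O[Si](C)(C)C(C)(C)C)C(C)(C)c1c(Br)c(O)c(C)cc1C
F2 | step 10 | potassium phenolate of F1 (not isolated) | CS(=O)(=O)OCC[C@H](O[Si](C)(C)C(C)(C)C)C(C)(C)c1c(Br)c([O-])c(C)cc1C.[K+]
F3 | step 10 | (3S,10R)-6-bromo-3-(tert-butyldimethylsilyloxy)-11-nor-drima-5,8-dien-7-one | C1=C(C)C(=O)C(Br)=C2C(C)(C)[C@@H](O[Si](C)(C)C(C)(C)C)CC[C@]12C
F4 | step 11 | 3β-(tert-butyldimethylsilyloxy)-11-(isopropoxydimethylsilyl)-7-(trimethylsilyloxy)-9βH-drima-5,7-diene (not isolated) | CC(C)O[Si](C)(C)C[C@@H]1C(C)=C(O[Si](C)(C)C)C=C2C(C)(C)[C@@H](O[Si](C)(C)C(C)(C)C)CC[C@]12C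
F5 | step 11 | 3β-(tert-butyldimethylsilyloxy)-11-(isopropoxydimethylsilyl)-8βH,9βH-drim-5-en-7-one | CC(C)O[Si](C)(C)C[C@@H]1[C@H](C)C(=O)C=C2C(C)(C)[C@@H](O[Si](C)(C)C(C)(C)C)CC[C@]12C
F6 | step 11 | 3β-(tert-butyldimethylsilyloxy)-11-hydroxy-8βH,9βH-drim-5-en-7-one | OC[C@@H]1[C@H](C)C(=O)C=C2C(C)(C)[C@@H](O[Si](C)(C)C(C)(C)C)CC[C@]12C
F7 | step 17 | 3β-(tert-butyldimethylsilyloxy)-5αH,9βH-drim-7-en-11-ol | OC[C@@H]1C(C)=CC[C@H]2C(C)(C)[C@@H](O[Si](C)(C)C(C)(C)C)CC[C@]12C
F8 | step 17 | 3β-(tert-butyldimethylsilyloxy)-5αH,9βH-drim-7-en-11-yl trifluoromethanesulfonate | FC(F)(F)S(=O)(=O)OC[C@@H]1C(C)=CC[C@H]2C(C)(C)[C@@H](O[Si](C)(C)C(C)(C)C)CC[C@]12C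
F9 | step 17 | 7-{[3β-(tert-butyldimethylsilyloxy)-5αH,9βH-drim-7-en-11-yl]oxy}-6,8-dimethoxy-2H-chromen-2-one | COc1cc2ccc(=O)oc2c(OC)c1OC[C@@H]1C(C)=CC[C@H]2C(C)(C)[C@@H](O[Si](C)(C)C(C)(C)C)CC[C@]12C
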